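The runs are simulated with constants of no real substance; the scatter is artificial.

In the dawn run the isomer of the product rises as target falls, so in a repeat you should watch the sum of the two as well as the isomer.

in all of them: solid substrate 0.12 M
- dawn: reagent 0.60 equiv; second substrate 0.20 equiv; run made earlier
- dusk: reagent 0.84 equiv; second substrate 0.20 equiv; run made earlier
- summer: reagent 1.3 equiv; second substrate 0.20 equiv; run made earlier
- spring: reagent 0.60 equiv; second substrate 0.30 equiv; run made earlier
- cedar: reagent 0.600 equiv; second substrate 0.200 equiv; everything together at the start; time 12 d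
- birch: reagent 0.600 equiv; second substrate 0.200 equiv (fed, over 5.0 d); all else is in the flask from the start; the feed brings no volume worth counting; time 12 d
- elm: reagent 0.600 equiv (fed, over 5.0 d); second substrate 0.200 equiv; all else is in the flask from the start; the feed brings no volume worth counting; time 12 d

| run | time / d | isomer of the product / % | target / % | solid substrate / % |
|---|---|---|---|---|
| dawn | 1.67 | 5.2 | 28.0 | 44.8 |
| dawn | 4.00 | 17.2 | 23.9 | 0.7 |
| dawn | 8.00 | 25.2 | 15.5 | 0.2 |
| dawn | 12.0 | 25.7 | 13.6 | 0.7 |
| dusk | 3.00 | 18.1 | 43.2 | 2.9 |
| dusk | 6.00 | 34.8 | 29.4 | 0 |
| dusk | 10.0 | 38.4 | 24.4 | 0.7 |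
| dusk | 12.0 | 40.2 | 23.6 | 0 |
| summer | 3.00 | 24.4 | 65.7 | 0 |
| summer | 6.00 | 49.6 | 49.8 | 0.1 |
| summer | 10.0 | 60.7 | 39.8 | 1.1 |
| summer | 12.0 | 61.6 | 36.6 | 0 |
| spring | 3.00 | 10.3 | 19.7 | 16.6 |
| spring | 6.00 | 16.9 | 15.7 | 0 |
| spring | 10.0 | 18.6 | 12.1 | 0.1 |
| spring | 12.0 | 18.5 | 11.0 | 0.3 |

(each reading ± 1 percentage point)

* the flask that comes out highest in amount of isomer of the product, in percent of the solid substrate charged, or "all alike" when all lie within 1.5 percentage points (cedar / birch / elm / all alike)
* isomer of the product at the end, in percent of the solid substrate charged, cedar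
* isomer of the product at the end, in percent of the solid substrate charged, birch
* isomer of the product at the end, in percent of the solid substrate charged, elm

- as a solid, counted per litre of solution: solid substrate
- at the start none of the solid substrate is in solution

Read the runs as a ladder. On the first rung, the second substrate takes reagent one for one: at 12.0 d, the sum stands at 39.3% in dawn, 63.8% in dusk and 29.5% in spring, while reagent less second substrate comes to 0.400, 0.640 and 0.300. Cedar charges 0.600 equiv of reagent, the limiting reagent, against 0.200 equiv of second substrate, leaving 0.400. This free surplus, the reagent charged less the second substrate that reaches it before it is gone, as a fraction of the solid charged, is what I carry.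

On the next rung, the solid dissolves: dawn has 44.8% of it left at 1.67 d, yet its sum is already 33.2%. On the last rung, target turns: the isomer's share of the sum in summer goes from 0.271 at 3.00 d to 0.627 at 12.0 d.

My reckoning is surplus times share. Cedar gives 25.1%. In birch, taking 1.67 d from dawn as the reagent's working time, 0.0668 of second substrate has arrived, so the surplus is 0.533 and the isomer 33.4%. In elm, where the second substrate is in the flask from the start, I keep 0.400 and expect cedar's figure.

The forecast, whose figures differ from mine, names birch, with 25.7% for cedar, 32% for birch and 24% for elm, saying of the fed second substrate: “The rest finds no reagent”.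

The flasks give 25.3% for cedar, 33.2% for birch and 26.7% for elm, so birch stands higher than the other two.

    starting material + reagent → target (k = 0.0470 M⁻¹ min⁻¹)
    second substrate + reagent → second product (k = 0.0900 M⁻¹ min⁻¹)
    target ⇌ isomer of the product (K = 1.80, k = 1.70 × 10⁻⁴ min⁻¹)
    solid substrate ⇌ starting material, rate k4*(cs4 - [starting material]) while solid is left; crystals form when [starting material] > cs4 (solubility = 0.120 M, k = 2.60 × 10⁻⁴ min⁻¹)

Elm is where my reckoning parts from the flask, with a sum of 43.1% against the surplus of 0.400 I kept for it, and 16% of its charged second substrate still there at the end. Now take cedar with 0.120 equiv of second substrate: its surplus is 0.480, and times the share of 0.627 that gives 30.1% of isomer. That neighbour ends with 17.7% of target and 30.3% of isomer.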